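**Remarks.** Labdane numbering is used throughout. The SMILES corresponds to (2S,4R,5S,9R,10S,13R), an ent‑labdane: H5 and H9 are anti to the C20 methyl, and C19 is the C4 carbon syn to C20. The half‑ester 10 is assumed to be purchasable. Numbers are given to substrates, intermediates and the organic reagents that deliver carbon or silicon to a product.

## Structural features

The target is a trans‑fused decalin (ring A: C1–C5 and C10; ring B: C5–C10) with a C9 side chain C11–C15 that ends in a carboxylic acid. Ring B holds a trisubstituted C7=C8 alkene with the C17 methyl on C8, so C9 is allylic and C8 is the one ring carbon that can be traced back to a carbonyl without touching a stereocentre. Three contiguous stereocentres, C9–C10–C5, include the quaternary C10 with its angular methyl C20. A second quaternary centre, C4, stands 1,3 to C10 and carries the equatorial C18 methyl and the axial acetoxymethyl C19, syn to C20. The C2 hydroxyl is equatorial (anti to C20) and sits between two methylenes that each adjoin a quaternary carbon; oxygen at C2 instead of C3, together with C19, is a 1,4‑dioxygen pattern that epoxide‑initiated polyene cyclisation does not deliver. C13 (R) is remote from the ring stereocentres and has to arrive as a separate, configurationally secure unit. Fragile points are the primary acetate beside a free secondary alcohol and a free acid (no late basic hydrolysis) and the C7=C8 alkene, which can migrate under acid. The real difficulty is the C5/C10/C9 triad around quaternary C10, the axial oxygenated carbon on C4, and the regiodefined alkene.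

## Logic of the disconnections

**41 back to 36 (C15 oxidation level, C2–O).** The acid of 41 is taken back to the primary alcohol 39 and its silyl ether 38, so that no enolisable C15 carbonyl exists earlier. The C2–O bond of 38 is then cut to the C1=C2 alkene 36. The gain is that ring A needs no oxygen until the end. The forward hydroboration must choose the disubstituted ring A alkene over C7=C8, place boron on C2 and attack anti to the two axial groups C19 and C20.

**36 back to 30 (C19 oxidation level, C4–C18).** Acetate 36 comes from alcohol 34 and ester 33. The C4–C18 bond is cut, which gives 30, an ester with hydrogen at C4 that may be a mixture of epimers. The gain is that C4 need not be controlled anywhere earlier. The demand is that the planar enolate takes the methyl group on the face anti to C20.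

**30 back to 25 (C8–C17).** The C8–C17 bond is cut through the enol triflate 28 to the C8 ketone 25. The ketone defines the alkene position, makes C9 an epimerisable α‑carbon and makes C10 a former β‑carbon. The demand is kinetic enolisation towards C7, not C9.

**25 back to 22 (C9–H, then ring A at C1=C2).** The C9–H bond is traced to the alkylidene ketone 23, and ring A is opened at C1=C2 by retro‑metathesis to the triene 22. The gain is a monocyclic ring B template. The demand is that the vinyl arm on C10 and the C4 arm on C5 are trans.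

**22 back to 9 + 18 + 17 (key: C10–C1 and C9–C11).** Dehydration retron 20 is cut at C10–C1 and C9–C11 into enone 9, the vinyl nucleophile 18 and the chiral aldehyde 17. One operation creates quaternary C10 with the trans relation to C5 and attaches the whole side chain. The demand is 1,4‑addition anti to the C5 substituent and use of the enolate before it equilibrates.

**17 back to 10.** The aldehyde is traced through 16, 14 and the lactone 12 to the half‑ester 10. Choosing which terminus is reduced fixes C13 without any stereoselective step.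

**9 back to 1.** The C8 carbonyl is removed (allylic oxidation of 8), the C4–C3 bond is cut (enolate allylation of 5), and the C5–C4 bond is cut by a Claisen retron to the allylic alcohol 2, made from 1 by asymmetric reduction. The absolute configuration of the whole ring system therefore rests on one catalytic reduction followed by a stereospecific sigmatropic shift.

## Other disconnections considered

**Alternative 1:** (the first that comes to mind) Cut C4–C5 and C9–C10, so that both rings come from an acyclic polyene. The forward key step is a cascade cyclisation of the epoxy polyene A1, started by opening its 1,1‑disubstituted oxirane with Cp2TiCl (trivalent titanium) or a Lewis acid, to give the bicycle A2. The chosen plan is preferred for three reasons. The initiating C4 centre must carry both CH3 and CH2O, and nothing in a chair‑like transition state makes the CH2O group prefer the axial position syn to C20, so C4 would be left to chance. The C2 silyloxy group sits β to the initiating centre, which retards a cationic start and invites β‑elimination in the radical–titanium manifold. Termination would give 8(17)/7‑ene mixtures, and A1 with its isolated C2 stereocentre costs about as many steps as the ring B template.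

**Alternative 2:** Cut C9–C10 and C7=C8, with ring A made first. The forward key step is a Hosomi–Sakurai conjugate allylation of enone A3 with the terpenoid allylsilane A4, which already holds C8, C9 and C11–C17, to give A5; ring‑closing metathesis then gives A6. The union is very convergent. However, C9 would be set in an open transition state between a trisubstituted allylsilane and a β,β‑disubstituted enone. More seriously, in A6 C4 is an unactivated methylene β to the only carbonyl, so the quaternary C4 with its axial oxygenated carbon would need two further enone formations and conjugate additions. In the chosen plan C4 is an ester α‑carbon from the start.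

**Alternative 3:** Cut C9–C10 and C5–C6, so that ring B comes from a [4+2] cycloaddition. The forward key step is a Diels–Alder reaction of diene A7 with the (E)‑2‑methyl‑2‑enal A8. The endo rule places the formyl carbon (C1) syn to the C9 side chain, whereas the target needs the C20 methyl syn to it, so the expected adduct A9 belongs to the 9‑epi series. The 2‑methyl group of A7 also opposes the regiochemical preference of the 1‑alkyl group. The chosen plan sets the same C10/C5 relation through the well‑founded anti addition to a 4‑substituted cyclohexenone.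

Key step: step 9

## Steps

Step 1
Reactants: 1 2-methylcyclohex-2-en-1-one
Product: 2 (1R)-2-methylcyclohex-2-en-1-ol
Conditions: (S)-2-methyl-CBS-oxazaborolidine (10 mol %), BH3·SMe2, THF, −20 °C; MeOH
Reagents that add atoms: none
Why: Corey–Bakshi–Shibata reduction; the catalyst distinguishes the 2‑methylvinyl flank (large) from the CH2 flank (small), so hydride should add 1,2 to give the (R) carbinol.

Step 2
Reactants: 2 (1R)-2-methylcyclohex-2-en-1-ol; 3 triethyl orthoacetate
Product: 5 ethyl 2-[(1R)-2-methylcyclohex-2-en-1-yl]acetate, via ketene acetal 4 (not isolated)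
Conditions: MeC(OEt)3 (excess), EtCO2H (cat.), 140 °C, EtOH distilled off
Reagents that add atoms: triethyl orthoacetate, CC(OCC)(OCC)OCC
Why: Johnson–Claisen rearrangement; the suprafacial [3,3] shift should transfer the C9–O configuration to the new C5–C4 bond and leave the trisubstituted alkene at C9=C10.

Step 3
Reactants: 5 ethyl 2-[(1R)-2-methylcyclohex-2-en-1-yl]acetate; 6 allyl bromide
Product: 8 ethyl 2-[(1R)-2-methylcyclohex-2-en-1-yl]pent-4-enoate (C4 epimers), via lithium enolate 7 (not isolated)
Conditions: LiN(i-Pr)2, THF, −78 °C; CH2=CHCH2Br, −78 → 0 °C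
Reagents that add atoms: allyl bromide, C=CCBr
Why: Ester enolate alkylation; the new centre C4 is not controlled and need not be, because it is planarised again in step 15.

Step 4
Reactants: 8 ethyl 2-[(1R)-2-methylcyclohex-2-en-1-yl]pent-4-enoate
Product: 9 ethyl 2-[(1R)-2-methyl-4-oxocyclohex-2-en-1-yl]pent-4-enoate (C4 epimers)
Conditions: CrO3, 3,5-dimethylpyrazole, CH2Cl2, −20 °C
Reagents that add atoms: chromium trioxide, O=[Cr](=O)=O
Why: Allylic oxidation; C8 is the only allylic methylene of the trisubstituted ring alkene (C5 is a methine and cannot become a ketone), so the conjugated enone should form, while the allylic CH2 of the monosubstituted alkene is less reactive.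

Step 5
Reactants: 10 (3R)-5-methoxy-3-methyl-5-oxopentanoic acid
Product: 12 (4S)-4-methyloxan-2-one, via hydroxy acid 11 (not isolated)
Conditions: LiBH4, THF, 0 °C → rt; 2 M HCl; TsOH (cat.), PhMe, 40 °C
Reagents that add atoms: none
Why: LiBH4 reduces the ester but not the lithium carboxylate, and acid closes the δ‑lactone; the former acid carbon becomes C11 and the former ester carbon C15, which gives the required sense at C13 without touching it.

Step 6
Reactants: 12 (4S)-4-methyloxan-2-one; 13 N,O-dimethylhydroxylamine hydrochloride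
Product: 14 (3S)-5-hydroxy-N-methoxy-N,3-dimethylpentanamide
Conditions: MeNH(OMe)·HCl, AlMe3, CH2Cl2, 0 °C → rt; aq. potassium sodium tartrate (KNaC4H4O6)
Reagents that add atoms: N,O-dimethylhydroxylamine hydrochloride, CNOC.Cl
Why: Aluminium amide aminolysis of a lactone; the ring opens at the acyl carbon and frees the C15 hydroxyl.

Step 7
Reactants: 14 (3S)-5-hydroxy-N-methoxy-N,3-dimethylpentanamide; 15 tert-butyldimethylsilyl chloride
Product: 16 (3S)-5-[(tert-butyldimethylsilyl)oxy]-N-methoxy-N,3-dimethylpentanamide
Conditions: TBSCl, imidazole, DMF, rt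
Reagents that add atoms: tert-butyldimethylsilyl chloride, CC(C)(C)[Si](C)(C)Cl
Why: Silylation of the primary alcohol; C15 is carried at the alcohol level so that no second enolisable ester is present in step 15.

Step 8
Reactants: 16 (3S)-5-[(tert-butyldimethylsilyl)oxy]-N-methoxy-N,3-dimethylpentanamide
Product: 17 (3S)-5-[(tert-butyldimethylsilyl)oxy]-3-methylpentanal
Conditions: i-Bu2AlH, THF, −78 °C; aq. potassium sodium tartrate
Reagents that add atoms: none
Why: Reduction of an N‑methoxy‑N‑methylamide stops at the chelated hemiaminal and releases the aldehyde on work‑up; the β‑stereocentre cannot epimerise.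

Step 9
Reactants: 9 ethyl 2-[(1R)-2-methyl-4-oxocyclohex-2-en-1-yl]pent-4-enoate; 17 (3S)-5-[(tert-butyldimethylsilyl)oxy]-3-methylpentanal; 18 vinylmagnesium bromide
Product: 20 ethyl 2-[(1R,2R)-3-{(3S)-5-[(tert-butyldimethylsilyl)oxy]-1-hydroxy-3-methylpentyl}-2-ethenyl-2-methyl-4-oxocyclohexyl]pent-4-enoate (isomers at C9 and C11 and C4), via bromomagnesium enolate 19 (not isolated)
Conditions: CH2=CHMgBr, CuBr·SMe2 (20 mol %), THF, −78 → −40 °C; then 17, −78 °C; aq. NH4Cl
Reagents that add atoms: vinylmagnesium bromide, C=C[Mg]Br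
Why: The closest known reaction type is the copper‑catalysed conjugate addition with enolate trapping (vicinal difunctionalisation of an enone, a three‑component coupling). CH2=CHMgBr and CuBr·SMe2 give a vinyl cuprate of monovalent copper that π‑complexes the enone, adds at C10 to a trivalent‑copper β‑adduct and reductively eliminates, leaving the regiodefined C8–C9 bromomagnesium enolate 19, which adds to the aldehyde through a closed six‑membered transition state before it can equilibrate. No ring is closed; the bonds formed are C10–C1 and C9–C11. At C10, A(1,2) strain with the vinylic C20 methyl holds the C5 side chain pseudoaxial and axial attack then comes from the opposite face, so the vinyl group should end anti to C4 and C20 syn to it, which is the relation of a trans ring fusion. C9 and C11 form as mixtures and need no control, since C11 becomes sp2 in step 10 and C9 is reset in step 12. The step needs 1,4‑ over 1,2‑addition (copper), face selectivity (the C5 stereocentre), regiospecific use of the enolate (aldehyde added at −78 °C) and sparing of the ester (low temperature).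

Step 10
Reactants: 20 aldol adduct
Product: 22 ethyl 2-[(1R,2R)-3-{(3R)-5-[(tert-butyldimethylsilyl)oxy]-3-methylpentylidene}-2-ethenyl-2-methyl-4-oxocyclohexyl]pent-4-enoate (E/Z and C4 isomers), via mesylate 21 (not isolated)
Conditions: MsCl, Et3N, CH2Cl2, 0 °C; then DBU, rt
Reagents that add atoms: none
Why: E1cB elimination of the β‑mesyloxy ketone; it removes the two uncontrolled centres C9 and C11 and gives the C9=C11 alkylidene ketone.

Step 11
Reactants: 22 alkylidene ketone triene
Product: 23 ethyl (13R)-15-[(tert-butyldimethylsilyl)oxy]-8-oxo-17,18-dinor-ent-labda-1,9(11)-dien-19-oate (C4 epimers; E/Z)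
Conditions: RuCl2(=CHPh)(PCy3)(H2IMes) (second-generation Grubbs catalyst, 5 mol %), CH2Cl2, 40 °C
Reagents that add atoms: none
Why: Ring‑closing metathesis of the vinyl group on C10 with the allyl terminus on C4 closes ring A as a cyclohexene (C1=C2); the two arms are trans on ring B, so the fusion is trans, and the trisubstituted, electron‑poor enone alkene should not take part.

Step 12
Reactants: 23 bicyclic alkylidene ketone
Product: 25 ethyl (13R)-15-[(tert-butyldimethylsilyl)oxy]-8-oxo-17,18-dinor-ent-labd-1-en-19-oate (C4 epimers), via copper enolate 24 (not isolated)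
Conditions: [(Ph3P)CuH]6, PhMe, H2O, rt
Reagents that add atoms: none
Why: Conjugate reduction by the hydride of monovalent copper; hydride adds to C11 and the C8–C9 enolate is protonated at C9 anti to the axial C20 methyl, giving the equatorial side chain. This is also the more stable epimer at this ketone α‑carbon, so both E and Z isomers of 23 should converge.

Step 13
Reactants: 25 bicyclic ketone; 26 N-phenylbis(trifluoromethanesulfonimide)
Product: 28 ethyl (13R)-15-[(tert-butyldimethylsilyl)oxy]-8-{[(trifluoromethyl)sulfonyl]oxy}-17,18-dinor-ent-labda-1,7-dien-19-oate (C4 epimers), via potassium enolate 27 (not isolated)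
Conditions: KN(SiMe3)2, THF, −78 °C; PhNTf2, −78 → 0 °C
Reagents that add atoms: N-phenylbis(trifluoromethanesulfonimide), O=S(=O)(N(c1ccccc1)S(=O)(=O)C(F)(F)F)C(F)(F)F
Why: Kinetic deprotonation should occur at the C7 methylene, not at the hindered C9 methine beside quaternary C10; O‑triflation fixes the alkene at C7=C8.

Step 14
Reactants: 28 enol triflate; 29 methylmagnesium bromide
Product: 30 ethyl (13R)-15-[(tert-butyldimethylsilyl)oxy]-18-nor-ent-labda-1,7-dien-19-oate (C4 epimers)
Conditions: MeMgBr, Fe(acac)3 (5 mol %), THF/NMP, −30 → 0 °C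
Reagents that add atoms: methylmagnesium bromide, C[Mg]Br
Why: Iron‑catalysed cross‑coupling of an alkenyl triflate with a Grignard reagent; it is fast at low temperature, spares the hindered ester and keeps the alkene at C7=C8 with the C17 methyl on C8.

Step 15
Reactants: 30 diene ester; 31 iodomethane
Product: 33 ethyl (13R)-15-[(tert-butyldimethylsilyl)oxy]-ent-labda-1,7-dien-19-oate, via lithium enolate 32 (not isolated)
Conditions: LiN(i-Pr)2, THF, −78 → −30 °C; MeI, DMPU, −78 → 0 °C
Reagents that add atoms: iodomethane, CI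
Why: Ester enolate alkylation; both C4 epimers give the same planar enolate, and MeI should approach anti to the 1,3‑related axial C20 methyl, so the new methyl is equatorial and the ester axial (syn to C20), as in known C4 alkylations of 10‑methyldecalin esters.

Step 16
Reactants: 33 quaternary ester
Product: 34 (13R)-15-[(tert-butyldimethylsilyl)oxy]-ent-labda-1,7-dien-19-ol
Conditions: LiAlH4, Et2O, 0 °C → rt
Reagents that add atoms: none
Why: Hydride reduction of the neopentyl ester; the silyl ether and both alkenes are inert.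

Step 17
Reactants: 34 neopentyl alcohol; 35 acetic anhydride
Product: 36 (13R)-15-[(tert-butyldimethylsilyl)oxy]-ent-labda-1,7-dien-19-yl acetate
Conditions: Ac2O, pyridine, DMAP (cat.), CH2Cl2, rt
Reagents that add atoms: acetic anhydride, CC(=O)OC(C)=O
Why: Acylation of the only free hydroxyl; done before C2 is oxygenated so that no diol has to be differentiated.

Step 18
Reactants: 36 diene acetate
Product: 38 (2S,13R)-15-[(tert-butyldimethylsilyl)oxy]-2-hydroxy-ent-labd-7-en-19-yl acetate, via alkylborane 37 (not isolated)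
Conditions: 9-BBN, THF, 60 °C; then 30% H2O2, pH 7 phosphate buffer, 0 °C → rt
Reagents that add atoms: hydrogen peroxide, OO
Why: Hydroboration–oxidation; the cis‑disubstituted C1=C2 alkene should react far faster than the hindered trisubstituted C7=C8. Boron goes to C2 because C1 is neopentyl, and syn addition anti to the axial C19 and C20 groups gives, after oxidation with retention, the equatorial (2S) alcohol; buffered peroxide spares the acetate.

Step 19
Reactants: 38 silyl ether
Product: 39 (2S,13R)-2,15-dihydroxy-ent-labd-7-en-19-yl acetate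
Conditions: HF·pyridine, THF, 0 °C → rt
Reagents that add atoms: none
Why: Fluoride cleavage of the primary silyl ether; the acetate cannot migrate to the C2 hydroxyl because the two groups are trans across ring A.

Step 20
Reactants: 39 diol acetate
Product: 41 (2S,13R)-19-acetoxy-2-hydroxy-ent-labd-7-en-15-oic acid (CNP0162900.1), via aldehyde 40 (not isolated)
Conditions: TEMPO (20 mol %), PhI(OAc)2, MeCN/H2O, rt
Reagents that add atoms: water, O
Why: Oxoammonium oxidation; it should select the unhindered primary alcohol over the secondary C2 hydroxyl, and the aldehyde hydrate is oxidised on to the acid in the aqueous medium.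

## Compound list

1 | 2-methylcyclohex-2-en-1-one | CC1=CCCCC1=O | starting material
2 | (1R)-2-methylcyclohex-2-en-1-ol | CC1=CCCC[C@H]1O | intermediate
3 | triethyl orthoacetate | CC(OCC)(OCC)OCC | starting material
4 | 1-ethoxy-1-{[(1R)-2-methylcyclohex-2-en-1-yl]oxy}ethene (ketene acetal, not isolated) | CC1=CCCC[C@H]1OC(=C)OCC | intermediate
5 | ethyl 2-[(1R)-2-methylcyclohex-2-en-1-yl]acetate | CC1=CCCC[C@@H]1CC(=O)OCC | intermediate
6 | allyl bromide | C=CCBr | starting material
7 | lithium enolate of 5 (not isolated) | CC1=CCCC[C@@H]1C=C(O[Li])OCC | intermediate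
8 | ethyl 2-[(1R)-2-methylcyclohex-2-en-1-yl]pent-4-enoate (C4 epimers) | CC1=CCCC[C@@H]1C(CC=C)C(=O)OCC | intermediate
9 | ethyl 2-[(1R)-2-methyl-4-oxocyclohex-2-en-1-yl]pent-4-enoate (C4 epimers) | CC1=CC(=O)CC[C@@H]1C(CC=C)C(=O)OCC | intermediate
10 | (3R)-5-methoxy-3-methyl-5-oxopentanoic acid (monomethyl (R)-3-methylglutarate) | OC(=O)C[C@@H](C)CC(=O)OC | starting material
11 | (3S)-5-hydroxy-3-methylpentanoic acid (not isolated) | OC(=O)C[C@@H](C)CCO | intermediate
12 | (4S)-4-methyloxan-2-one | O=C1C[C@@H](C)CCO1 | intermediate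
13 | N,O-dimethylhydroxylamine hydrochloride | CNOC.Cl | starting material
14 | (3S)-5-hydroxy-N-methoxy-N,3-dimethylpentanamide | CON(C)C(=O)C[C@@H](C)CCO | intermediate
15 | tert-butyldimethylsilyl chloride | CC(C)(C)[Si](C)(C)Cl | starting material
16 | (3S)-5-[(tert-butyldimethylsilyl)oxy]-N-methoxy-N,3-dimethylpentanamide | CON(C)C(=O)C[C@@H](C)CCO[Si](C)(C)C(C)(C)C | intermediate
17 | (3S)-5-[(tert-butyldimethylsilyl)oxy]-3-methylpentanal | O=CC[C@@H](C)CCO[Si](C)(C)C(C)(C)C | intermediate
18 | vinylmagnesium bromide | C=C[Mg]Br | starting material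
19 | bromomagnesium enolate (C8–O, C8=C9) of the conjugate adduct (not isolated) | C=C[C@@]1(C)C=C(O[Mg]Br)CC[C@@H]1C(CC=C)C(=O)OCC | intermediate
20 | ethyl 2-[(1R,2R)-3-{(3S)-5-[(tert-butyldimethylsilyl)oxy]-1-hydroxy-3-methylpentyl}-2-ethenyl-2-methyl-4-oxocyclohexyl]pent-4-enoate (isomers at C9, C11, C4) | C=C[C@@]1(C)C(C(O)C[C@@H](C)CCO[Si](C)(C)C(C)(C)C)C(=O)CC[C@@H]1C(CC=C)C(=O)OCC | intermediate
21 | methanesulfonate of 20 (not isolated) | C=C[C@@]1(C)C(C(OS(C)(=O)=O)C[C@@H](C)CCO[Si](C)(C)C(C)(C)C)C(=O)CC[C@@H]1C(CC=C)C(=O)OCC | intermediate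
22 | ethyl 2-[(1R,2R)-3-{(3R)-5-[(tert-butyldimethylsilyl)oxy]-3-methylpentylidene}-2-ethenyl-2-methyl-4-oxocyclohexyl]pent-4-enoate (E/Z; C4 epimers) | C=C[C@@]1(C)C(=CC[C@@H](C)CCO[Si](C)(C)C(C)(C)C)C(=O)CC[C@@H]1C(CC=C)C(=O)OCC | intermediate
23 | ethyl (13R)-15-[(tert-butyldimethylsilyl)oxy]-8-oxo-17,18-dinor-ent-labda-1,9(11)-dien-19-oate (C4 epimers; E/Z) | CCOC(=O)C1CC=C[C@@]2(C)C(=CC[C@@H](C)CCO[Si](C)(C)C(C)(C)C)C(=O)CC[C@H]12 | intermediate
24 | monovalent copper enolate (C8–O, C8=C9) (not isolated) | CCOC(=O)C1CC=C[C@@]2(C)C(CC[C@@H](C)CCO[Si](C)(C)C(C)(C)C)=C(O[Cu])CC[C@H]12 | intermediate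
25 | ethyl (13R)-15-[(tert-butyldimethylsilyl)oxy]-8-oxo-17,18-dinor-ent-labd-1-en-19-oate (C4 epimers) | CCOC(=O)C1CC=C[C@@]2(C)[C@H](CC[C@@H](C)CCO[Si](C)(C)C(C)(C)C)C(=O)CC[C@H]12 | intermediate
26 | N-phenylbis(trifluoromethanesulfonimide) | O=S(=O)(N(c1ccccc1)S(=O)(=O)C(F)(F)F)C(F)(F)F | starting material
27 | potassium enolate (C8–O, C7=C8) of 25 (not isolated) | CCOC(=O)C1CC=C[C@@]2(C)[C@H](CC[C@@H](C)CCO[Si](C)(C)C(C)(C)C)C(O[K])=CC[C@H]12 | intermediate
28 | ethyl (13R)-15-[(tert-butyldimethylsilyl)oxy]-8-{[(trifluoromethyl)sulfonyl]oxy}-17,18-dinor-ent-labda-1,7-dien-19-oate (C4 epimers) | CCOC(=O)C1CC=C[C@@]2(C)[C@H](CC[C@@H](C)CCO[Si](C)(C)C(C)(C)C)C(OS(=O)(=O)C(F)(F)F)=CC[C@H]12 | intermediate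
29 | methylmagnesium bromide | C[Mg]Br | starting material
30 | ethyl (13R)-15-[(tert-butyldimethylsilyl)oxy]-18-nor-ent-labda-1,7-dien-19-oate (C4 epimers) | CCOC(=O)C1CC=C[C@@]2(C)[C@H](CC[C@@H](C)CCO[Si](C)(C)C(C)(C)C)C(C)=CC[C@H]12 | intermediate
31 | iodomethane | CI | starting material
32 | lithium enolate (C4=C19) of 30 (not isolated) | CCOC(O[Li])=C1CC=C[C@@]2(C)[C@H](CC[C@@H](C)CCO[Si](C)(C)C(C)(C)C)C(C)=CC[C@H]12 | intermediate
33 | ethyl (13R)-15-[(tert-butyldimethylsilyl)oxy]-ent-labda-1,7-dien-19-oate | CCOC(=O)[C@]1(C)CC=C[C@@]2(C)[C@H](CC[C@@H](C)CCO[Si](C)(C)C(C)(C)C)C(C)=CC[C@H]12 | intermediate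
34 | (13R)-15-[(tert-butyldimethylsilyl)oxy]-ent-labda-1,7-dien-19-ol | OC[C@]1(C)CC=C[C@@]2(C)[C@H](CC[C@@H](C)CCO[Si](C)(C)C(C)(C)C)C(C)=CC[C@H]12 | intermediate
35 | acetic anhydride | CC(=O)OC(C)=O | starting material
36 | (13R)-15-[(tert-butyldimethylsilyl)oxy]-ent-labda-1,7-dien-19-yl acetate | CC(=O)OC[C@]1(C)CC=C[C@@]2(C)[C@H](CC[C@@H](C)CCO[Si](C)(C)C(C)(C)C)C(C)=CC[C@H]12 | intermediate
37 | B-(C2)-alkyl-9-borabicyclo[3.3.1]nonane adduct of 36 (not isolated) | CC(=O)OC[C@]1(C)C[C@@H](B3C4CCCC3CCC4)C[C@@]2(C)[C@H](CC[C@@H](C)CCO[Si](C)(C)C(C)(C)C)C(C)=CC[C@H]12 | intermediate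
38 | (2S,13R)-15-[(tert-butyldimethylsilyl)oxy]-2-hydroxy-ent-labd-7-en-19-yl acetate | CC(=O)OC[C@]1(C)C[C@@H](O)C[C@@]2(C)[C@H](CC[C@@H](C)CCO[Si](C)(C)C(C)(C)C)C(C)=CC[C@H]12 | intermediate
39 | (2S,13R)-2,15-dihydroxy-ent-labd-7-en-19-yl acetate | CC(=O)OC[C@]1(C)C[C@@H](O)C[C@@]2(C)[C@H](CC[C@@H](C)CCO)C(C)=CC[C@H]12 | intermediate
40 | (2S,13R)-19-acetoxy-2-hydroxy-ent-labd-7-en-15-al (not isolated) | CC(=O)OC[C@]1(C)C[C@@H](O)C[C@@]2(C)[C@H](CC[C@@H](C)CC=O)C(C)=CC[C@H]12 | intermediate
41 | (2S,13R)-19-acetoxy-2-hydroxy-ent-labd-7-en-15-oic acid, (2S,4R,5S,9R,10S,13R), CNP0162900.1 | CC(=O)OC[C@]1(C)C[C@@H](O)C[C@@]2(C)[C@H](CC[C@@H](C)CC(=O)O)C(C)=CC[C@H]12 | target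

## Step count and least certain steps

Total: 20 steps. Longest linear sequence: 16 steps (steps 1–4 and 9–20; the branch of steps 5–8 followed by 9–20 is equally long).

**Step 9 (key step).** The most likely failure is incomplete conjugate addition: C10 is flanked by the branched C5 side chain, so the Grignard reagent may add 1,2 or deprotonate the enone at the γ‑position. A second risk is proton transfer or retro‑aldol at the hindered enolate, so that the aldehyde is not captured. The fallback separates the two bond formations and changes the second from a metal‑enolate aldol to a Lewis‑acid‑mediated addition of an isolated enol silane. It sets out from 9: lithium divinylcuprate (CH2=CH)2CuLi with Me3SiCl in THF at −78 °C should force the 1,4‑addition and deliver the trimethylsilyl enol ether of the conjugate adduct F1. A Mukaiyama aldol addition of F1 to 17 with BF3·OEt2 in CH2Cl2 at −78 °C then gives 20, where the route is rejoined.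

**Step 4.** Hydrogen abstraction at the tertiary allylic C5–H or at the allylic CH2 of the pentenyl arm, and over‑oxidation, may erode the regioselectivity of the chromium oxidation. The fallback replaces C–H oxidation by an alkene‑based 1,3‑oxygen transposition and sets out from 8. Peracid epoxidation (m‑CPBA, CH2Cl2, 0 °C) of the more electron‑rich ring alkene gives the epoxide ethyl 2-[(1R)-2,3-epoxy-2-methylcyclohexyl]pent-4-enoate F2. Opening at the secondary carbon C9 with PhSeNa (from PhSeSePh and NaBH4, EtOH) gives the hydroxy selenide ethyl 2-[(1R)-2-hydroxy-2-methyl-3-(phenylselanyl)cyclohexyl]pent-4-enoate F3. Oxidation with H2O2 and syn elimination, which can only run towards C8, gives the tertiary allylic alcohol ethyl 2-[(1R)-2-hydroxy-2-methylcyclohex-3-en-1-yl]pent-4-enoate F4. Oxidative 1,3‑transposition with pyridinium chlorochromate (CH2Cl2, rt) returns to 9.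

**Step 18.** Competitive hydroboration of the C7=C8 alkene, or imperfect C2/C1 regioselection, would give isomeric alcohols. The fallback moves the hydroboration to a stage at which the ring B alkene is an electron‑poor enol triflate, and sets out from 28.
- 9‑BBN followed by buffered H2O2 gives the alcohol ethyl (13R)-15-[(tert-butyldimethylsilyl)oxy]-2-hydroxy-8-{[(trifluoromethyl)sulfonyl]oxy}-17,18-dinor-ent-labd-7-en-19-oate F5.
- TBSCl and imidazole give its silyl ether ethyl (13R)-2,15-bis[(tert-butyldimethylsilyl)oxy]-8-{[(trifluoromethyl)sulfonyl]oxy}-17,18-dinor-ent-labd-7-en-19-oate F6.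
- MeMgBr with Fe(acac)3 gives ethyl (13R)-2,15-bis[(tert-butyldimethylsilyl)oxy]-18-nor-ent-labd-7-en-19-oate F7.
- LiN(i-Pr)2 then MeI, now on a saturated chair in which the axial C20 methyl shields one face even more clearly, gives ethyl (13R)-2,15-bis[(tert-butyldimethylsilyl)oxy]-ent-labd-7-en-19-oate F8.
- LiAlH4 gives (13R)-2,15-bis[(tert-butyldimethylsilyl)oxy]-ent-labd-7-en-19-ol F9.
- Ac2O and pyridine give (13R)-2,15-bis[(tert-butyldimethylsilyl)oxy]-ent-labd-7-en-19-yl acetate F10.
- HF·pyridine removes both silyl groups and returns to 39.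

## Further compounds

F1 | step 9 | trimethylsilyl enol ether (C8–O, C8=C9) of ethyl 2-[(1R,2R)-2-ethenyl-2-methyl-4-oxocyclohexyl]pent-4-enoate | C=C[C@@]1(C)C=C(O[Si](C)(C)C)CC[C@@H]1C(CC=C)C(=O)OCC
F2 | step 4 | ethyl 2-[(1R)-2,3-epoxy-2-methylcyclohexyl]pent-4-enoate (epoxide anti to the side chain) | C[C@]12O[C@H]1CCC[C@@H]2C(CC=C)C(=O)OCC
F3 | step 4 | ethyl 2-[(1R)-2-hydroxy-2-methyl-3-(phenylselanyl)cyclohexyl]pent-4-enoate | C[C@]1(O)[C@H]([Se]c2ccccc2)CCC[C@@H]1C(CC=C)C(=O)OCC
F4 | step 4 | ethyl 2-[(1R)-2-hydroxy-2-methylcyclohex-3-en-1-yl]pent-4-enoate | C[C@]1(O)C=CCC[C@@H]1C(CC=C)C(=O)OCC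
F5 | step 18 | ethyl (13R)-15-[(tert-butyldimethylsilyl)oxy]-2-hydroxy-8-{[(trifluoromethyl)sulfonyl]oxy}-17,18-dinor-ent-labd-7-en-19-oate (2-OH anti to C20; C4 epimers) | CCOC(=O)C1C[C@@H](O)C[C@@]2(C)[C@H](CC[C@@H](C)CCO[Si](C)(C)C(C)(C)C)C(OS(=O)(=O)C(F)(F)F)=CC[C@H]12
F6 | step 18 | ethyl (13R)-2,15-bis[(tert-butyldimethylsilyl)oxy]-8-{[(trifluoromethyl)sulfonyl]oxy}-17,18-dinor-ent-labd-7-en-19-oate (C4 epimers) | CCOC(=O)C1C[C@@H](O[Si](C)(C)C(C)(C)C)C[C@@]2(C)[C@H](CC[C@@H](C)CCO[Si](C)(C)C(C)(C)C)C(OS(=O)(=O)C(F)(F)F)=CC[C@H]12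
F7 | step 18 | ethyl (13R)-2,15-bis[(tert-butyldimethylsilyl)oxy]-18-nor-ent-labd-7-en-19-oate (C4 epimers) | CCOC(=O)C1C[C@@H](O[Si](C)(C)C(C)(C)C)C[C@@]2(C)[C@H](CC[C@@H](C)CCO[Si](C)(C)C(C)(C)C)C(C)=CC[C@H]12
F8 | step 18 | ethyl (13R)-2,15-bis[(tert-butyldimethylsilyl)oxy]-ent-labd-7-en-19-oate | CCOC(=O)[C@]1(C)C[C@@H](O[Si](C)(C)C(C)(C)C)C[C@@]2(C)[C@H](CC[C@@H](C)CCO[Si](C)(C)C(C)(C)C)C(C)=CC[C@H]12
F9 | step 18 | (13R)-2,15-bis[(tert-butyldimethylsilyl)oxy]-ent-labd-7-en-19-ol | OC[C@]1(C)C[C@@H](O[Si](C)(C)C(C)(C)C)C[C@@]2(C)[C@H](CC[C@@H](C)CCO[Si](C)(C)C(C)(C)C)C(C)=CC[C@H]12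
F10 | step 18 | (13R)-2,15-bis[(tert-butyldimethylsilyl)oxy]-ent-labd-7-en-19-yl acetate | CC(=O)OC[C@]1(C)C[C@@H](O[Si](C)(C)C(C)(C)C)C[C@@]2(C)[C@H](CC[C@@H](C)CCO[Si](C)(C)C(C)(C)C)C(C)=CC[C@H]12
A1 | alternative 1 | methyl (3R,6E,10E,13S)-13-[(tert-butyldimethylsilyl)oxy]-3,7,11-trimethyl-14-(2-methyloxiran-2-yl)tetradeca-6,10-dienoate | COC(=O)C[C@H](C)CC/C=C(\C)CC/C=C(\C)C[C@H](O[Si](C)(C)C(C)(C)C)CC1(C)CO1
A2 | alternative 1 | methyl (2S,13R)-2-[(tert-butyldimethylsilyl)oxy]-19-hydroxy-ent-labd-8(17)-en-15-oate | OC[C@]1(C)C[C@@H](O[Si](C)(C)C(C)(C)C)C[C@@]2(C)[C@H](CC[C@@H](C)CC(=O)OC)C(=C)CC[C@H]12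
A3 | alternative 2 | (4S)-3-methyl-4-(prop-2-en-1-yl)cyclohex-2-en-1-one | C=CC[C@@H]1CCC(=O)C=C1C
A4 | alternative 2 | tert-butyldimethyl{[(3R,6E)-3,7-dimethyl-8-(trimethylsilyl)oct-6-en-1-yl]oxy}silane | C[Si](C)(C)C/C(C)=C/CC[C@@H](C)CCO[Si](C)(C)C(C)(C)C
A5 | alternative 2 | conjugate allylation adduct, 4-allyl-3-methyl-3-[7-(tert-butyldimethylsilyloxy)-2,5-dimethylhept-1-en-3-yl]cyclohexan-1-one with the target configuration at C5, C9, C10, C13 | C=CC[C@@H]1CCC(=O)C[C@@]1(C)[C@H](CC[C@@H](C)CCO[Si](C)(C)C(C)(C)C)C(C)=C
A6 | alternative 2 | (13R)-15-[(tert-butyldimethylsilyl)oxy]-18,19-dinor-ent-labd-7-en-2-one | C1CC(=O)C[C@@]2(C)[C@H](CC[C@@H](C)CCO[Si](C)(C)C(C)(C)C)C(C)=CC[C@H]12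
A7 | alternative 3 | methyl (3R,6E)-3,7-dimethylnona-6,8-dienoate | C=C/C(C)=C/CC[C@@H](C)CC(=O)OC
A8 | alternative 3 | methyl (3E)-4-methyl-5-oxopent-3-enoate | O=C/C(C)=C/CC(=O)OC
A9 | alternative 3 | endo Diels–Alder adduct of A7 and A8, formyl syn to the C9 side chain (9-epi series) | O=C[C@@]1(C)[C@@H](CC[C@@H](C)CC(=O)OC)C(C)=CC[C@@H]1CC(=O)OC
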